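Ring A is numbered C1 (butyryl), C2 (OH), C3 (CH2 bridge), C4 (OH), C5 (CH3), C6 (OCH3); ring B is the propionylfilicinic acid ring.
Cuts, in order: the bond from the bridge CH2 to ring B; the C1–butyryl bond; C4–C5, C6–C1 and C3–C4 of ring A; last, the two ring bonds of a cyclobutenone made from a ketene and tert-butoxyacetylene.
Enabling feature: ring A has oxygen on the alternate carbons C2, C4 and C6. C4–O can come from a ketene carbonyl, C6–OCH3 with C5–CH3 from 1-methoxypropyne, and C2–O with C3–CH2 from a 3-alkoxy-4-alkylcyclobutenone, so connectivity alone places the single methyl ether between C1 and C5.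
Forward: four-membered ring, then ring A by benzannulation, bromination and acylation at C1, loss of tert-butyl. Ring B comes from dearomatising gem-dimethylation of propionylphloroglucinol, and the halves are joined last through an ortho-quinone methide.
Stereochemistry: the target has no stereocentre; the one centre of the cyclobutenone is racemic and vanishes on aromatisation.

Key step: step 6

Assumption: ring B with its acyl group is a freely equilibrating β-triketone system, and every ring B compound is written in the enol form used in the target SMILES.

Step 1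
Reactants: 1 chloroacetaldehyde dimethyl acetal (2-chloro-1,1-dimethoxyethane)
Product: 3 methyl prop-1-ynyl ether (1-methoxypropyne), via sodium methoxyacetylide 2 (not isolated)
Conditions: NaNH2 (3 equiv), liq NH3, −33 °C; then MeI; H2O work-up, distillation
Reagents that add atoms: iodomethane, CI
Why: Double elimination (MeOH, then HCl) from the chloroacetal gives the sodium alkoxyacetylide, and its SN2 alkylation in liquid ammonia is the standard preparation of 1-alkoxy-1-alkynes.

Step 2
Reactants: 4 trichloroethylene
Product: 6 (E)-1,2-dichlorovinyl tert-butyl ether, via dichloroacetylene 5 (not isolated)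
Conditions: KOtBu, THF, −78 °C → rt
Reagents that add atoms: potassium tert-butoxide, CC(C)(C)[O-].[K+]
Why: Dehydrochlorination followed by anti addition of tert-butoxide to the chloroalkyne (elimination–addition) is the usual entry to 1,2-dichlorovinyl ethers, and the hazardous alkyne is consumed as it forms.

Step 3
Reactants: 6 (E)-1,2-dichlorovinyl tert-butyl ether
Product: 9 tert-butoxyacetylene, via tert-butoxychloroacetylene 7 (not isolated), via lithium tert-butoxyacetylide 8 (not isolated)
Conditions: n-BuLi (2.2 equiv), Et2O, −78 → −40 °C; then H2O, −78 → 0 °C; kept as a cold ethereal solution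
Reagents that add atoms: none
Why: Deprotonation with β-elimination of LiCl, then chlorine–lithium exchange and protonation, is the established ynol ether synthesis from dichlorovinyl ethers, and cold handling suppresses the retro-ene loss of isobutene.

Step 4
Reactants: 10 3-methoxypropanoic acid
Product: 11 3-methoxypropanoyl chloride
Conditions: (COCl)2, DMF (cat), CH2Cl2, 0 °C → rt; distillation
Reagents that add atoms: oxalyl chloride, O=C(Cl)C(=O)Cl
Why: DMF-catalysed acid chloride formation is routine, and the methyl ether, unlike a silyl ether, is indifferent to the HCl released.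

Step 5
Reactants: 11 3-methoxypropanoyl chloride; 9 tert-butoxyacetylene
Product: 13 rac-3-tert-butoxy-4-(methoxymethyl)cyclobut-2-en-1-one, via (methoxymethyl)ketene 12 (not isolated)
Conditions: Et3N, Et2O, 0 °C → rt, 11 (1.5 equiv) added slowly
Reagents that add atoms: none
Why: Dehydrochlorination keeps the aldoketene dilute, and its [2+2] cycloaddition with the ynol ether (terminal nucleophilic alkyne carbon to the ketene carbonyl carbon) is the standard route to 3-alkoxy-4-substituted cyclobutenones; the C4 stereocentre forms racemic and is erased in step 6.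

Step 6
Reactants: 13 rac-3-tert-butoxy-4-(methoxymethyl)cyclobut-2-en-1-one; 3 methyl prop-1-ynyl ether (1-methoxypropyne)
Product: 18 3-tert-butoxy-5-methoxy-2-(methoxymethyl)-6-methylphenol, via vinylketene 14 (not isolated), via vinylcyclobutenone 15 (not isolated), via dienylketene 16 (not isolated), via cyclohexadienone 17 (not isolated)
Conditions: 3 (3 equiv), PhMe, sealed tube, 110 → 140 °C
Reagents that add atoms: none
Why: Danheiser benzannulation: conrotatory 4π opening of 13, with the CH2OMe group turning outward, gives vinylketene 14, and the methyl-bearing nucleophilic carbon of 3 attacks its carbonyl carbon in a regioselective [2+2] cycloaddition to give 15 (bonds C4–C5 and C6–C1 of ring A). A second 4π opening gives dienylketene 16, ring A closes by a disrotatory 6π electrocyclisation that forms C3–C4 of the six-membered carbocycle, and dienone 17 tautomerises irreversibly to phenol 18. The closest known reaction type is the benzannulation of 3-alkylcyclobutenones with 1-alkoxyalkynes to resorcinol monoethers, and the opening required of 13 is of the same class as that of the 3-alkoxy-4-vinylcyclobutenones through which every such reaction passes. No stereocentre is created in the product, since those of 13, 15 and 17 are racemic and disappear on aromatisation. The only selectivity needed is the orientation of the ketene–alkyne [2+2], which the polarisation of the ynol ether secures, while the tert-butoxy group is cross-conjugated in 14 and leaves the ketene carbon electrophilic. The O-methyl group of 3 has no β-hydrogen, so the alkyne cannot fragment by retro-ene at these temperatures.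

Step 7
Reactants: 18 3-tert-butoxy-5-methoxy-2-(methoxymethyl)-6-methylphenol
Product: 19 4-bromo-3-tert-butoxy-5-methoxy-2-(methoxymethyl)-6-methylphenol
Conditions: NBS (1.0 equiv), CH2Cl2, dark, −78 → −20 °C
Reagents that add atoms: N-bromosuccinimide, O=C1CCC(=O)N1Br
Why: Electrophilic aromatic bromination can only strike the single ring C–H, which is para to the free hydroxyl and flanked by two alkoxy groups, and NBS releases no strong acid that would endanger the tert-butyl or benzylic ether.

Step 8
Reactants: 19 4-bromo-3-tert-butoxy-5-methoxy-2-(methoxymethyl)-6-methylphenol; 20 N-methoxy-N-methylbutanamide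
Product: 22 1-[2-tert-butoxy-4-hydroxy-6-methoxy-3-(methoxymethyl)-5-methylphenyl]butan-1-one, via dilithiated arene 21 (not isolated)
Conditions: t-BuLi (3.1 equiv), THF, −78 °C; then 20, −78 → 0 °C; aq NH4Cl
Reagents that add atoms: none
Why: Irreversible bromine–lithium exchange on the lithium phenoxide followed by a Weinreb ketone synthesis installs the butyryl group at C1 under basic conditions that both acid-labile ethers tolerate, and the reaction stops at the ketone.

Step 9
Reactants: 22 1-[2-tert-butoxy-4-hydroxy-6-methoxy-3-(methoxymethyl)-5-methylphenyl]butan-1-one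
Product: 23 1-[2,4-dihydroxy-6-methoxy-3-(methoxymethyl)-5-methylphenyl]butan-1-one
Conditions: HCl (1.25 M in MeOH), 40 °C
Reagents that add atoms: none
Why: Acid solvolysis (SN1) of the crowded aryl tert-butyl ether is helped by the hydrogen bond of the freed C2 hydroxyl to the ketone, and in methanol any acid-induced exchange at the benzylic ether only regenerates the same methyl ether.

Step 10
Reactants: 24 phloroglucinol
Product: 25 1-(2,4,6-trihydroxyphenyl)propan-1-one
Conditions: EtCOCl, AlCl3, CH2Cl2/MeNO2, 0 → 40 °C; aq HCl
Reagents that add atoms: propanoyl chloride, CCC(=O)Cl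
Why: Friedel–Crafts C-acylation of phloroglucinol is routine and stops at the chelated, deactivated monoketone.

Step 11
Reactants: 25 1-(2,4,6-trihydroxyphenyl)propan-1-one
Product: 26 propionylfilicinic acid (3,5-dihydroxy-6,6-dimethyl-2-propanoylcyclohexa-2,4-dien-1-one)
Conditions: NaOMe (3 equiv), MeI (2.2 equiv), MeOH, 0 °C → rt; aq HCl
Reagents that add atoms: iodomethane, CI
Why: Dearomatising geminal C-methylation of the acylphloroglucinol polyanion is the established access to acylfilicinic acids, and limiting the iodomethane leaves the second ring C–H free for the final union.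

Step 12
Reactants: 23 1-[2,4-dihydroxy-6-methoxy-3-(methoxymethyl)-5-methylphenyl]butan-1-one; 26 propionylfilicinic acid
Product: 28 aspidin PB, via ortho-quinone methide 27 (not isolated)
Conditions: TFA (5 equiv), CH2Cl2, 0 °C → rt
Reagents that add atoms: none
Why: Acid expels methanol from the 2,4,6-trioxygenated benzylic ether to give ortho-quinone methide 27 or its protonated form, Michael-type addition of the only ring C–H of enol 26 with re-aromatisation forms the methylene bridge, and the fully substituted ring A cannot condense with itself at carbon.

Compound list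
1 | chloroacetaldehyde dimethyl acetal (2-chloro-1,1-dimethoxyethane) | COC(CCl)OC | starting material
2 | sodium methoxyacetylide | COC#[C-].[Na+] | intermediate
3 | methyl prop-1-ynyl ether (1-methoxypropyne) | CC#COC | intermediate
4 | trichloroethylene | ClC=C(Cl)Cl | starting material
5 | dichloroacetylene | ClC#CCl | intermediate
6 | (E)-1,2-dichlorovinyl tert-butyl ether | CC(C)(C)O/C(Cl)=C\Cl | intermediate
7 | tert-butoxychloroacetylene | CC(C)(C)OC#CCl | intermediate
8 | lithium tert-butoxyacetylide | [Li]C#COC(C)(C)C | intermediate
9 | tert-butoxyacetylene | C#COC(C)(C)C | intermediate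
10 | 3-methoxypropanoic acid | COCCC(=O)O | starting material
11 | 3-methoxypropanoyl chloride | COCCC(=O)Cl | intermediate
12 | (methoxymethyl)ketene (3-methoxyprop-1-en-1-one) | COCC=C=O | intermediate
13 | rac-3-tert-butoxy-4-(methoxymethyl)cyclobut-2-en-1-one | COCC1C(=O)C=C1OC(C)(C)C | intermediate
14 | (Z)-3-tert-butoxy-5-methoxypenta-1,3-dien-1-one (vinylketene) | O=C=C/C(OC(C)(C)C)=C/COC | intermediate
15 | rac-4-[(Z)-1-tert-butoxy-3-methoxyprop-1-enyl]-3-methoxy-2-methylcyclobut-2-en-1-one (vinylcyclobutenone) | O=C1C(C)=C(OC)C1/C(OC(C)(C)C)=C/COC | intermediate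
16 | (3E,5Z)-5-tert-butoxy-3,7-dimethoxy-2-methylhepta-1,3,5-trien-1-one (dienylketene) | O=C=C(C)/C(OC)=C\C(OC(C)(C)C)=C\COC | intermediate
17 | rac-5-tert-butoxy-3-methoxy-6-(methoxymethyl)-2-methylcyclohexa-2,4-dien-1-one | O=C1C(C)=C(OC)C=C(OC(C)(C)C)C1COC | intermediate
18 | 3-tert-butoxy-5-methoxy-2-(methoxymethyl)-6-methylphenol | COCc1c(O)c(C)c(OC)cc1OC(C)(C)C | intermediate
19 | 4-bromo-3-tert-butoxy-5-methoxy-2-(methoxymethyl)-6-methylphenol | COCc1c(O)c(C)c(OC)c(Br)c1OC(C)(C)C | intermediate
20 | N-methoxy-N-methylbutanamide | CCCC(=O)N(C)OC | starting material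
21 | lithium 3-tert-butoxy-4-lithio-5-methoxy-2-(methoxymethyl)-6-methylphenoxide | [Li]Oc1c(C)c(OC)c([Li])c(OC(C)(C)C)c1COC | intermediate
22 | 1-[2-tert-butoxy-4-hydroxy-6-methoxy-3-(methoxymethyl)-5-methylphenyl]butan-1-one | CCCC(=O)c1c(OC(C)(C)C)c(COC)c(O)c(C)c1OC | intermediate
23 | 1-[2,4-dihydroxy-6-methoxy-3-(methoxymethyl)-5-methylphenyl]butan-1-one | CCCC(=O)c1c(O)c(COC)c(O)c(C)c1OC | intermediate
24 | phloroglucinol | Oc1cc(O)cc(O)c1 | starting material
25 | 1-(2,4,6-trihydroxyphenyl)propan-1-one | CCC(=O)c1c(O)cc(O)cc1O | intermediate
26 | propionylfilicinic acid (3,5-dihydroxy-6,6-dimethyl-2-propanoylcyclohexa-2,4-dien-1-one) | CCC(=O)C1=C(O)C=C(O)C(C)(C)C1=O | intermediate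
27 | 4-butanoyl-3-hydroxy-5-methoxy-6-methyl-2-methylidenecyclohexa-3,5-dien-1-one (ortho-quinone methide) | CCCC(=O)C1=C(O)C(=C)C(=O)C(C)=C1OC | intermediate
28 | aspidin PB, 4-[(3-butanoyl-2,6-dihydroxy-4-methoxy-5-methylphenyl)methyl]-3,5-dihydroxy-6,6-dimethyl-2-propanoylcyclohexa-2,4-dien-1-one | CCCC(=O)c1c(O)c(CC2=C(O)C(C)(C)C(=O)C(C(=O)CC)=C2O)c(O)c(C)c1OC | target

Total step count: 12. Longest linear sequence: 8 steps (2, 3, 5, 6, 7, 8, 9, 12).

Steps most likely to fail

Step 6.
- The first ring opening sacrifices the vinylogous ester conjugation of the cyclobutenone and may be slow.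
- At the temperature then needed, several processes can compete:
  - loss of isobutene from the tert-butyl ether;
  - thermal loss of methanol from the ortho-hydroxybenzyl ether of the product;
  - acylation of the product phenol by the vinylketene;
  - a [1,5]-hydrogen shift in the inward-rotated vinylketene.
- The fallback gives up the annulation and differentiates the oxygens of an intact phloroglucinol ring with protecting groups. It sets out from 24 and comes back at 28, using 26 from step 11.
- Friedel–Crafts acylation of 24 with butanoyl chloride and AlCl3 should give 1-(2,4,6-trihydroxyphenyl)butan-1-one F1. Mono-C-methylation (MeI, 1 equiv, NaOMe, MeOH) should give 1-(2,4,6-trihydroxy-3-methylphenyl)butan-1-one F2.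
- MOMCl (2.2 equiv) with i-Pr2NEt should cap the para hydroxyl and the less hindered ortho hydroxyl. The chelated hydroxyl next to the methyl group stays free in 1-[2-hydroxy-4,6-bis(methoxymethoxy)-3-methylphenyl]butan-1-one F3.
- MeI with K2CO3 in DMF should then give 1-[2-methoxy-4,6-bis(methoxymethoxy)-3-methylphenyl]butan-1-one F4. HCl in MeOH should free 1-(2,4-dihydroxy-6-methoxy-5-methylphenyl)butan-1-one F5.
- A Mannich reaction with N,N-dimethylmethyleneiminium iodide at the only free ring carbon should give 1-{3-[(dimethylamino)methyl]-2,4-dihydroxy-6-methoxy-5-methylphenyl}butan-1-one F6. Heating F6 with 26 in dioxane should release the same quinone methide 27 and lead to 28.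

Step 5.
- Three processes can erode the cycloaddition: dimerisation of the monosubstituted ketene, amine-induced β-elimination of methoxide from the acid chloride, and retro-ene decay of the ynol ether.
- The fallback generates the ketene without base by a Wolff rearrangement. It sets out from 9 and comes back at 13.
- Commercial methoxyacetyl chloride is acylated onto TMSCHN2 to give 1-diazo-3-methoxypropan-2-one F7.
- Irradiation of F7 (300 nm, Et2O, 0 °C) in the presence of 9 should produce ketene 12 at a low stationary concentration. The same [2+2] cycloaddition then gives 13.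

Step 12.
- Under acid the union is reversible, so methylene transfer between the two rings can scramble the partners into symmetrical dimers.
- Cyclodehydration between a ring A hydroxyl and a ring B enol, or O-alkylation of the enol, may also intervene.
- The fallback changes the way the electrophile is released, from acid ionisation of an ether to acid-free thermal elimination from a better leaving group. It sets out from 23 and comes back at 28.
- Solvolytic exchange of 23 in AcOH with NaOAc at 80 °C should give (3-butanoyl-2,6-dihydroxy-4-methoxy-5-methylphenyl)methyl acetate F8.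
- Heating F8 with 26 in toluene at 110 °C should generate 27 under neutral conditions and deliver 28.

Further compounds
F1 | step 6 | 1-(2,4,6-trihydroxyphenyl)butan-1-one | CCCC(=O)c1c(O)cc(O)cc1O
F2 | step 6 | 1-(2,4,6-trihydroxy-3-methylphenyl)butan-1-one | CCCC(=O)c1c(O)cc(O)c(C)c1O
F3 | step 6 | 1-[2-hydroxy-4,6-bis(methoxymethoxy)-3-methylphenyl]butan-1-one | CCCC(=O)c1c(O)c(C)c(OCOC)cc1OCOC
F4 | step 6 | 1-[2-methoxy-4,6-bis(methoxymethoxy)-3-methylphenyl]butan-1-one | CCCC(=O)c1c(OC)c(C)c(OCOC)cc1OCOC
F5 | step 6 | 1-(2,4-dihydroxy-6-methoxy-5-methylphenyl)butan-1-one | CCCC(=O)c1c(O)cc(O)c(C)c1OC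
F6 | step 6 | 1-{3-[(dimethylamino)methyl]-2,4-dihydroxy-6-methoxy-5-methylphenyl}butan-1-one | CCCC(=O)c1c(O)c(CN(C)C)c(O)c(C)c1OC
F7 | step 5 | 1-diazo-3-methoxypropan-2-one | COCC(=O)C=[N+]=[N-]
F8 | step 12 | (3-butanoyl-2,6-dihydroxy-4-methoxy-5-methylphenyl)methyl acetate | CCCC(=O)c1c(O)c(COC(C)=O)c(O)c(C)c1OC
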